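**Retrosynthetic overview**

1. Target ⇐ acidolysis/lactonisation (C6–O–C12, last ring) and C8 angeloylation of a bicyclic tert-butyl 12-oate that carries the free C8 alcohol.
2. Key disconnection C7–C8: indium-catalysed electroreductive Barbier macrocyclisation of a C8 aldehyde onto a (Z)-2-(bromomethyl)enoate; it closes the ten-membered ring and sets C7 and C8 from C6.
3. Bromide ⇐ Morita–Baylis–Hillman reaction/bromination at a C7 α-silyloxy aldehyde; C8 aldehyde ⇐ oxidative cleavage of an allyl group on C10.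
4. Furanone (first ring) ⇐ addition of a C2–C7 acetylide to a lactic-acid-derived dioxolanone (C10 by self-regeneration of the D-lactic acid centre), then gold-catalysed 5-endo cyclisation.
5. Alkyne ⇐ D-glutamic-acid lactone: C6 bought, C4 set cis to it by hydrogenation. Ring order: furanone → ten-membered carbocycle → α-methylene lactone.

Assumption: D-lactic acid and (R)-5-(trityloxymethyl)dihydrofuran-2(3H)-one (the trityl ether of the D-glutamic acid lactone) are bought as such.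

Notation: C-numbers are the germacrane numbers of the target (C1 ketone, C2=C3, C3–O–C10 ether, C6 lactone oxygen, C8 ester, C11=C13, C12 carbonyl, C15 hydroxymethyl); TBS = tert-butyldimethylsilyl, TBSO = tert-butyldimethylsilyloxy, Tr = trityl.

**Route**

Step 1
Reactants: 1 D-lactic acid [(R)-2-hydroxypropanoic acid]
Product: 2 (2R,5R)-2-tert-butyl-5-methyl-1,3-dioxolan-4-one
Conditions: pivalaldehyde, p-TsOH·H2O (cat.), H2SO4 (cat.), pentane, reflux, Dean–Stark; recrystallise at −78 °C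
Reagents that add atoms: pivalaldehyde CC(C)(C)C=O
Why: Acid-catalysed acetalisation (Seebach dioxolanone formation) under thermodynamic control puts the tert-butyl group cis to the methyl group, so the new acetal centre (2R) is set by the lactic acid centre and the cis isomer is purified by crystallisation.

Step 2
Reactants: 2 (2R,5R)-2-tert-butyl-5-methyl-1,3-dioxolan-4-one
Product: 4 (2R,5S)-5-allyl-2-tert-butyl-5-methyl-1,3-dioxolan-4-one, via lithium enolate 3 (not isolated)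
Conditions: LiN(iPr)2, THF, −78 °C; allyl bromide, −78 → −30 °C
Reagents that add atoms: allyl bromide C=CCBr
Why: Enolate alkylation with self-regeneration of the stereocentre: allyl bromide attacks the planar enolate on the face opposite the tert-butyl group, which gives the quaternary carbon (future C10) as the 5S isomer with overall retention.

Step 3
Reactants: 5 (R)-5-(trityloxymethyl)dihydrofuran-2(3H)-one
Product: 7 (5R,E)-3-[(TBSO)methylene]-5-(trityloxymethyl)dihydrofuran-2(3H)-one, via sodium formyl enolate 6 (not isolated)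
Conditions: NaH, HCO2Et, THF, 0 °C → rt; then TBSCl, DMF, 0 °C
Reagents that add atoms: ethyl formate CCOC=O; TBSCl CC(C)(C)[Si](C)(C)Cl
Why: Claisen formylation of the lactone and O-silylation of the stabilised enolate give the silyl enol ether without touching the C5 centre (future C6), and the alkene geometry does not matter because it is hydrogenated next.

Step 4
Reactants: 7 (5R,E)-3-[(TBSO)methylene]-5-(trityloxymethyl)dihydrofuran-2(3H)-one
Product: 8 (3S,5R)-3-[(TBSO)methyl]-5-(trityloxymethyl)dihydrofuran-2(3H)-one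
Conditions: H2 (1 atm), 5 wt% Rh/Al2O3, EtOAc, rt
Reagents that add atoms: none
Why: Heterogeneous catalytic hydrogenation delivers hydrogen to the alkene face opposite the bulky trityloxymethyl group, which places the silyloxymethyl group cis to it and sets the future C4 as 3S.

Step 5
Reactants: 8 (3S,5R)-3-[(TBSO)methyl]-5-(trityloxymethyl)dihydrofuran-2(3H)-one
Product: 10 (2R,4R)-4-[(TBSO)methyl]-1-(trityloxy)hex-5-yn-2-ol, via lactol 9 (not isolated)
Conditions: iBu2AlH, CH2Cl2, −78 °C; then dimethyl (1-diazo-2-oxopropyl)phosphonate, K2CO3, MeOH, 0 °C → rt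
Reagents that add atoms: dimethyl (1-diazo-2-oxopropyl)phosphonate COP(=O)(OC)C(=[N+]=[N-])C(C)=O
Why: Partial reduction to the lactol and Seyferth–Gilbert homologation with the Ohira–Bestmann reagent turn the masked aldehyde into the terminal alkyne under mild carbonate conditions that should leave the adjacent centre intact, and the ring oxygen is released as the C6 hydroxyl.

Step 6
Reactants: 10 (2R,4R)-4-[(TBSO)methyl]-1-(trityloxy)hex-5-yn-2-ol
Product: 11 (2R,4R)-2-(TBSO)-4-[(TBSO)methyl]-1-(trityloxy)hex-5-yne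
Conditions: TBSCl, imidazole, DMF, rt
Reagents that add atoms: TBSCl CC(C)(C)[Si](C)(C)Cl
Why: Silyl ether formation blocks the secondary hydroxyl so that it cannot add to the ynone or the furanone later.

Step 7
Reactants: 11 (2R,4R)-2-(TBSO)-4-[(TBSO)methyl]-1-(trityloxy)hex-5-yne; 4 (2R,5S)-5-allyl-2-tert-butyl-5-methyl-1,3-dioxolan-4-one
Product: 14 (S)-2-allyl-2-methyl-5-[(2S,4R)-1,4-bis(TBSO)-5-(trityloxy)pentan-2-yl]furan-3(2H)-one, via lithium acetylide 12 (not isolated), via hydroxy ynone 13 (not isolated)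
Conditions: nBuLi, THF, −78 °C; then 4, −78 → −40 °C; aq. NH4Cl; crude product with (Ph3P)AuCl (2 mol%), AgOTf (2 mol%), toluene, rt
Reagents that add atoms: none
Why: Acyl substitution of the acetylide on the dioxolanone (an activated ester whose tetrahedral adduct loses pivalaldehyde on work-up) gives the α′-hydroxy ynone, and monovalent-gold-catalysed 5-endo-dig oxa-cyclisation of the tertiary alcohol onto the alkyne closes the 3(2H)-furanone under neutral conditions that leave C10 and C4 untouched.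

Step 8
Reactants: 14 (S)-2-allyl-2-methyl-5-[(2S,4R)-1,4-bis(TBSO)-5-(trityloxy)pentan-2-yl]furan-3(2H)-one
Product: 15 (S)-2-allyl-5-[(2S,4R)-1,4-bis(TBSO)-5-hydroxypentan-2-yl]-2-methylfuran-3(2H)-one
Conditions: ZnBr2, CH2Cl2, 0 °C → rt; aq. NaHCO3
Reagents that add atoms: none
Why: Lewis-acid detritylation ionises only the trityl ether (stabilised cation) and leaves the two TBS ethers, the furanone and the allyl group alone.

Step 9
Reactants: 15 (S)-2-allyl-5-[(2S,4R)-1,4-bis(TBSO)-5-hydroxypentan-2-yl]-2-methylfuran-3(2H)-one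
Product: 16 (2R,4S)-4-[(S)-5-allyl-5-methyl-4-oxo-4,5-dihydrofuran-2-yl]-2,5-bis(TBSO)pentanal
Conditions: Dess–Martin periodinane, CH2Cl2, 0 °C → rt
Reagents that add atoms: none
Why: Dess–Martin oxidation gives the C7 aldehyde under near-neutral conditions that do not epimerise the α-silyloxy centre C6.

Step 10
Reactants: 16 (2R,4S)-4-[(S)-5-allyl-5-methyl-4-oxo-4,5-dihydrofuran-2-yl]-2,5-bis(TBSO)pentanal
Product: 17 tert-butyl (4R,6S)-6-[(S)-5-allyl-5-methyl-4-oxo-4,5-dihydrofuran-2-yl]-4,7-bis(TBSO)-3-hydroxy-2-methyleneheptanoate (C3 epimers)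
Conditions: tert-butyl acrylate (10 equiv), quinuclidine (0.5 equiv), MeOH (1 equiv), rt, 48 h
Reagents that add atoms: tert-butyl acrylate C=CC(=O)OC(C)(C)C
Why: Morita–Baylis–Hillman reaction of the activated α-silyloxy aldehyde joins C7 to C11, and the uncontrolled carbinol centre is erased in the next step.

Step 11
Reactants: 17 tert-butyl (4R,6S)-6-[(S)-5-allyl-5-methyl-4-oxo-4,5-dihydrofuran-2-yl]-4,7-bis(TBSO)-3-hydroxy-2-methyleneheptanoate
Product: 18 tert-butyl (2Z,4R,6S)-6-[(S)-5-allyl-5-methyl-4-oxo-4,5-dihydrofuran-2-yl]-2-(bromomethyl)-4,7-bis(TBSO)hept-2-enoate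
Conditions: NBS, Me2S, CH2Cl2, 0 °C → rt
Reagents that add atoms: N-bromosuccinimide BrN1C(=O)CCC1=O
Why: Corey–Kim-type activation of the allylic alcohol and SN2′ displacement by bromide give the favoured (Z)-2-(bromomethyl)enoate, with C6 cis to the CH2Br group.

Step 12
Reactants: 18 tert-butyl (2Z,4R,6S)-6-[(S)-5-allyl-5-methyl-4-oxo-4,5-dihydrofuran-2-yl]-2-(bromomethyl)-4,7-bis(TBSO)hept-2-enoate
Product: 20 tert-butyl (2Z,4R,6S)-2-(bromomethyl)-4,7-bis(TBSO)-6-[(S)-5-methyl-4-oxo-5-(2-oxoethyl)-4,5-dihydrofuran-2-yl]hept-2-enoate, via diol 19 (not isolated)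
Conditions: OsO4 (2 mol%), NaIO4 (4 equiv), 2,6-lutidine, dioxane/H2O (3:1), rt
Reagents that add atoms: OsO4 O=[Os](=O)(=O)=O (oxygen donor, re-formed by NaIO4 [Na+].[O-]I(=O)(=O)=O)
Why: Lemieux–Johnson oxidation dihydroxylates only the electron-rich monosubstituted alkene and cleaves the diol to the C8 aldehyde, while the electron-poor enoate and the push–pull furanone alkene are left alone.

Step 13
Reactants: 20 tert-butyl (2Z,4R,6S)-2-(bromomethyl)-4,7-bis(TBSO)-6-[(S)-5-methyl-4-oxo-5-(2-oxoethyl)-4,5-dihydrofuran-2-yl]hept-2-enoate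
Product: 22 tert-butyl (4S,6R,7R,8R,10S)-6,15-bis(TBSO)-8-hydroxy-1-oxo-3,10-epoxygermacra-2,11(13)-dien-12-oate, via allylindium dibromide 21 (not isolated)
Conditions: InBr3 (20 mol%), aluminium anode, graphite cathode, nBu4NBr (0.1 M), THF/DMF (9:1), undivided cell, constant current (2.2 F/mol), 20 added over 10 h to 2 mM, rt; aq. NH4Cl
Reagents that add atoms: none
Why: Proposed new method: the cathode reduces trivalent indium (InBr3) to monovalent indium at a potential well positive of the reduction of the aldehyde, the furanone or the allylic bromide itself, monovalent indium inserts into the activated C13–Br bond to give the (Z)-allylindium 21, and this adds intramolecularly to the C8 aldehyde through a six-membered chair (Zimmerman–Traxler) transition state with C9 equatorial and the Z substituent C6 axial, which forms the C7–C8 bond and the ten-membered ring with C8–OH syn to C6, while allylic strain keeps H6 in the alkene plane so that the aldehyde attacks C7 anti to the C6 silyloxy group (C7 and C8 are both set by the bought C6 centre); slow electrogeneration of the organoindium gives pseudo-high dilution, Al3+ from the anode takes up the alkoxide so that indium turns over, the tert-butyl ester blocks lactonisation onto C8, and the closest known reactions are the indium-catalysed electrochemical Barbier allylation of aldehydes with simple allyl bromides and the stoichiometric indium- or chromium-mediated Barbier macrocyclisations of 2-(alkoxycarbonyl)allyl bromides.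

Step 14
Reactants: 22 tert-butyl (4S,6R,7R,8R,10S)-6,15-bis(TBSO)-8-hydroxy-1-oxo-3,10-epoxygermacra-2,11(13)-dien-12-oate
Product: 23 tert-butyl (4S,6R,7R,8R,10S)-8-angeloyloxy-6,15-bis(TBSO)-1-oxo-3,10-epoxygermacra-2,11(13)-dien-12-oate
Conditions: angelic acid, 2,4,6-trichlorobenzoyl chloride, Et3N, toluene, rt, 2 h; then 22, 80 °C
Reagents that add atoms: angelic acid C/C=C(/C)C(=O)O
Why: Yamaguchi esterification through the preformed mixed anhydride, run without DMAP, acylates the hindered C8 alcohol with retention and without isomerising the angelate to the tiglate.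

Step 15
Reactants: 23 tert-butyl (4S,6R,7R,8R,10S)-8-angeloyloxy-6,15-bis(TBSO)-1-oxo-3,10-epoxygermacra-2,11(13)-dien-12-oate
Product: 25 (4S,6R,7S,8R,10S)-8-angeloyloxy-15-hydroxy-1-oxo-3,10-epoxygermacra-2,11(13)-dien-12,6-olide, via seco hydroxy acid 24 (not isolated)
Conditions: TFA/CH2Cl2/H2O (9:10:1), 0 °C → rt; aq. NaHCO3
Reagents that add atoms: none
Why: Acidolysis removes the tert-butyl ester and both TBS ethers, and the freed C6 hydroxyl lactonises onto C12 (five-membered ring, retention at C6) to give the trans-fused α-methylene-γ-butyrolactone whose configuration was fixed in steps 4 and 13.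

**Compound list**

1 | D-lactic acid [(R)-2-hydroxypropanoic acid] | C[C@@H](O)C(=O)O | starting material
2 | (2R,5R)-2-tert-butyl-5-methyl-1,3-dioxolan-4-one | C[C@H]1O[C@@H](C(C)(C)C)OC1=O | intermediate
3 | lithium (2R)-2-tert-butyl-5-methyl-1,3-dioxol-4-olate (lithium enolate of 2) | CC1=C([O-])O[C@H](C(C)(C)C)O1.[Li+] | intermediate
4 | (2R,5S)-5-allyl-2-tert-butyl-5-methyl-1,3-dioxolan-4-one | C[C@@]1(CC=C)O[C@@H](C(C)(C)C)OC1=O | intermediate
5 | (R)-5-(trityloxymethyl)dihydrofuran-2(3H)-one | O=C1CC[C@H](COC(c2ccccc2)(c2ccccc2)c2ccccc2)O1 | starting material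
6 | sodium enolate of (5R)-3-formyl-5-(trityloxymethyl)dihydrofuran-2(3H)-one | [Na+].[O-]C=C1C[C@H](COC(c2ccccc2)(c2ccccc2)c2ccccc2)OC1=O | intermediate
7 | (5R,E)-3-[(TBSO)methylene]-5-(trityloxymethyl)dihydrofuran-2(3H)-one | O=C1/C(=C/O[Si](C)(C)C(C)(C)C)C[C@H](COC(c2ccccc2)(c2ccccc2)c2ccccc2)O1 | intermediate
8 | (3S,5R)-3-[(TBSO)methyl]-5-(trityloxymethyl)dihydrofuran-2(3H)-one (cis) | O=C1[C@H](CO[Si](C)(C)C(C)(C)C)C[C@H](COC(c2ccccc2)(c2ccccc2)c2ccccc2)O1 | intermediate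
9 | (3S,5R)-3-[(TBSO)methyl]-5-(trityloxymethyl)tetrahydrofuran-2-ol (lactol, anomers) | OC1[C@H](CO[Si](C)(C)C(C)(C)C)C[C@H](COC(c2ccccc2)(c2ccccc2)c2ccccc2)O1 | intermediate
10 | (2R,4R)-4-[(TBSO)methyl]-1-(trityloxy)hex-5-yn-2-ol | C#C[C@H](CO[Si](C)(C)C(C)(C)C)C[C@@H](O)COC(c1ccccc1)(c1ccccc1)c1ccccc1 | intermediate
11 | (2R,4R)-2-(TBSO)-4-[(TBSO)methyl]-1-(trityloxy)hex-5-yne | C#C[C@H](CO[Si](C)(C)C(C)(C)C)C[C@@H](O[Si](C)(C)C(C)(C)C)COC(c1ccccc1)(c1ccccc1)c1ccccc1 | intermediate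
12 | lithium acetylide of 11 | [Li+].[C-]#C[C@H](CO[Si](C)(C)C(C)(C)C)C[C@@H](O[Si](C)(C)C(C)(C)C)COC(c1ccccc1)(c1ccccc1)c1ccccc1 | intermediate
13 | (4S,8R,10R)-10-(TBSO)-8-[(TBSO)methyl]-4-hydroxy-4-methyl-11-(trityloxy)undec-1-en-6-yn-5-one | C=CC[C@](C)(O)C(=O)C#C[C@H](CO[Si](C)(C)C(C)(C)C)C[C@@H](O[Si](C)(C)C(C)(C)C)COC(c1ccccc1)(c1ccccc1)c1ccccc1 | intermediate
14 | (S)-2-allyl-2-methyl-5-[(2S,4R)-1,4-bis(TBSO)-5-(trityloxy)pentan-2-yl]furan-3(2H)-one | C=CC[C@]1(C)OC(=CC1=O)[C@H](CO[Si](C)(C)C(C)(C)C)C[C@@H](O[Si](C)(C)C(C)(C)C)COC(c1ccccc1)(c1ccccc1)c1ccccc1 | intermediate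
15 | (S)-2-allyl-5-[(2S,4R)-1,4-bis(TBSO)-5-hydroxypentan-2-yl]-2-methylfuran-3(2H)-one | C=CC[C@]1(C)OC(=CC1=O)[C@H](CO[Si](C)(C)C(C)(C)C)C[C@@H](O[Si](C)(C)C(C)(C)C)CO | intermediate
16 | (2R,4S)-4-[(S)-5-allyl-5-methyl-4-oxo-4,5-dihydrofuran-2-yl]-2,5-bis(TBSO)pentanal | C=CC[C@]1(C)OC(=CC1=O)[C@H](CO[Si](C)(C)C(C)(C)C)C[C@@H](O[Si](C)(C)C(C)(C)C)C=O | intermediate
17 | tert-butyl (4R,6S)-6-[(S)-5-allyl-5-methyl-4-oxo-4,5-dihydrofuran-2-yl]-4,7-bis(TBSO)-3-hydroxy-2-methyleneheptanoate (C3 epimers) | C=CC[C@]1(C)OC(=CC1=O)[C@H](CO[Si](C)(C)C(C)(C)C)C[C@@H](O[Si](C)(C)C(C)(C)C)C(O)C(=C)C(=O)OC(C)(C)C | intermediate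
18 | tert-butyl (2Z,4R,6S)-6-[(S)-5-allyl-5-methyl-4-oxo-4,5-dihydrofuran-2-yl]-2-(bromomethyl)-4,7-bis(TBSO)hept-2-enoate | C=CC[C@]1(C)OC(=CC1=O)[C@H](CO[Si](C)(C)C(C)(C)C)C[C@@H](O[Si](C)(C)C(C)(C)C)/C=C(\CBr)C(=O)OC(C)(C)C | intermediate
19 | tert-butyl (2Z,4R,6S)-2-(bromomethyl)-4,7-bis(TBSO)-6-[(5S)-5-(2,3-dihydroxypropyl)-5-methyl-4-oxo-4,5-dihydrofuran-2-yl]hept-2-enoate (diol epimers) | OCC(O)C[C@]1(C)OC(=CC1=O)[C@H](CO[Si](C)(C)C(C)(C)C)C[C@@H](O[Si](C)(C)C(C)(C)C)/C=C(\CBr)C(=O)OC(C)(C)C | intermediate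
20 | tert-butyl (2Z,4R,6S)-2-(bromomethyl)-4,7-bis(TBSO)-6-[(S)-5-methyl-4-oxo-5-(2-oxoethyl)-4,5-dihydrofuran-2-yl]hept-2-enoate | O=CC[C@]1(C)OC(=CC1=O)[C@H](CO[Si](C)(C)C(C)(C)C)C[C@@H](O[Si](C)(C)C(C)(C)C)/C=C(\CBr)C(=O)OC(C)(C)C | intermediate
21 | (Z)-allylindium dibromide from 20 (C13–InBr2 in place of C13–Br) | O=CC[C@]1(C)OC(=CC1=O)[C@H](CO[Si](C)(C)C(C)(C)C)C[C@@H](O[Si](C)(C)C(C)(C)C)/C=C(\C[In](Br)Br)C(=O)OC(C)(C)C | intermediate
22 | tert-butyl (4S,6R,7R,8R,10S)-6,15-bis(TBSO)-8-hydroxy-1-oxo-3,10-epoxygermacra-2,11(13)-dien-12-oate | C=C(C(=O)OC(C)(C)C)[C@H]1[C@H](O[Si](C)(C)C(C)(C)C)C[C@@H](CO[Si](C)(C)C(C)(C)C)C2=CC(=O)[C@](C)(C[C@H]1O)O2 | intermediate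
23 | tert-butyl (4S,6R,7R,8R,10S)-8-angeloyloxy-6,15-bis(TBSO)-1-oxo-3,10-epoxygermacra-2,11(13)-dien-12-oate | C=C(C(=O)OC(C)(C)C)[C@H]1[C@H](O[Si](C)(C)C(C)(C)C)C[C@@H](CO[Si](C)(C)C(C)(C)C)C2=CC(=O)[C@](C)(C[C@H]1OC(=O)/C(C)=C\C)O2 | intermediate
24 | (4S,6R,7S,8R,10S)-8-angeloyloxy-6,15-dihydroxy-1-oxo-3,10-epoxygermacra-2,11(13)-dien-12-oic acid | C=C(C(=O)O)[C@H]1[C@H](O)C[C@@H](CO)C2=CC(=O)[C@](C)(C[C@H]1OC(=O)/C(C)=C\C)O2 | intermediate
25 | (4S,6R,7S,8R,10S)-8-angeloyloxy-15-hydroxy-1-oxo-3,10-epoxygermacra-2,11(13)-dien-12,6-olide (CNP0108636.1) | C=C1C(=O)O[C@@H]2C[C@@H](CO)C3=CC(=O)[C@](C)(C[C@@H](OC(=O)/C(C)=C\C)[C@@H]12)O3 | target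

**Step count and risk**

Total step count: 15 (steps 1–2 for the C10 fragment, steps 3–6 for the C2–C7 fragment, steps 7–15 after union).
Longest linear sequence: 13 steps (5 → 25, steps 3–15).

Steps most likely to fail:

Step 13 (the new electrochemical macrocyclisation). Risks are the strain of the bicyclic ten-membered ring, loss of the Z geometry of the allylindium (which would erode the syn selectivity), β-elimination of the C6 silyloxy group from a metallotropic isomer, and base-induced β-elimination of the furanone oxygen from the C8 aldehyde.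

Step 10 (Morita–Baylis–Hillman reaction). The aldehyde is hindered and its α-silyloxy centre C6 can epimerise during a slow amine-mediated reaction with the sluggish tert-butyl acrylate. Fallback: from 16, Horner–Wadsworth–Emmons olefination with tert-butyl 2-(diethoxyphosphoryl)-3-[(4-methoxybenzyl)oxy]propanoate (NaH, THF, −78 → 0 °C) gives the trisubstituted enoate with the aldehyde chain trans to the ester, tert-butyl (2E,4R,6S)-6-[(S)-5-allyl-5-methyl-4-oxo-4,5-dihydrofuran-2-yl]-4,7-bis(TBSO)-2-[(4-methoxybenzyloxy)methyl]hept-2-enoate F1. DDQ (CH2Cl2/pH 7 buffer) frees the allylic alcohol tert-butyl (2E,4R,6S)-6-[(S)-5-allyl-5-methyl-4-oxo-4,5-dihydrofuran-2-yl]-4,7-bis(TBSO)-2-(hydroxymethyl)hept-2-enoate F2, and an Appel reaction (CBr4, PPh3, CH2Cl2, 0 °C) converts F2 into the bromide. The fallback sets out from 16 and comes back at 18.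

Step 5 (lactol to alkyne). The open form of lactol 9 is a β-silyloxy aldehyde with an α-stereocentre (future C4); carbonate in methanol may epimerise it or eliminate silanolate. Fallback: from 8, MeLi (THF, −78 °C) gives the methyl lactol (3S,5R)-3-[(TBSO)methyl]-2-methyl-5-(trityloxymethyl)tetrahydrofuran-2-ol F3. TBSOTf/2,6-lutidine traps its open form as the methyl ketone (3S,5R)-5-(TBSO)-3-[(TBSO)methyl]-6-(trityloxy)hexan-2-one F4. The kinetic lithium enolate of F4 (LiN(iPr)2, THF, −78 °C, deprotonation at the methyl group) is acylated by dioxolanone 4 in a Claisen condensation to the α′-hydroxy-1,3-diketone (4S,8S,10R)-10-(TBSO)-8-[(TBSO)methyl]-4-hydroxy-4-methyl-11-(trityloxy)undec-1-ene-5,7-dione F5. Acid-catalysed cyclodehydration of F5 (PPTS, benzene, rt) gives the furanone. The fallback sets out from 8 and comes back at 14, bypassing steps 5–7.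

**Further compounds**

F1 | step 10 | tert-butyl (2E,4R,6S)-6-[(S)-5-allyl-5-methyl-4-oxo-4,5-dihydrofuran-2-yl]-4,7-bis(TBSO)-2-[(4-methoxybenzyloxy)methyl]hept-2-enoate | C=CC[C@]1(C)OC(=CC1=O)[C@H](CO[Si](C)(C)C(C)(C)C)C[C@@H](O[Si](C)(C)C(C)(C)C)/C=C(\COCc1ccc(OC)cc1)C(=O)OC(C)(C)C
F2 | step 10 | tert-butyl (2E,4R,6S)-6-[(S)-5-allyl-5-methyl-4-oxo-4,5-dihydrofuran-2-yl]-4,7-bis(TBSO)-2-(hydroxymethyl)hept-2-enoate | C=CC[C@]1(C)OC(=CC1=O)[C@H](CO[Si](C)(C)C(C)(C)C)C[C@@H](O[Si](C)(C)C(C)(C)C)/C=C(\CO)C(=O)OC(C)(C)C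
F3 | step 5 | (3S,5R)-3-[(TBSO)methyl]-2-methyl-5-(trityloxymethyl)tetrahydrofuran-2-ol | CC1(O)[C@H](CO[Si](C)(C)C(C)(C)C)C[C@H](COC(c2ccccc2)(c2ccccc2)c2ccccc2)O1
F4 | step 5 | (3S,5R)-5-(TBSO)-3-[(TBSO)methyl]-6-(trityloxy)hexan-2-one | CC(=O)[C@H](CO[Si](C)(C)C(C)(C)C)C[C@@H](O[Si](C)(C)C(C)(C)C)COC(c1ccccc1)(c1ccccc1)c1ccccc1
F5 | step 5 | (4S,8S,10R)-10-(TBSO)-8-[(TBSO)methyl]-4-hydroxy-4-methyl-11-(trityloxy)undec-1-ene-5,7-dione | C=CC[C@](C)(O)C(=O)CC(=O)[C@H](CO[Si](C)(C)C(C)(C)C)C[C@@H](O[Si](C)(C)C(C)(C)C)COC(c1ccccc1)(c1ccccc1)c1ccccc1
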